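**Plan**

- Feature: in chromene numbering the pyran ring (O1, C2 with its two methyls, C3=C4, fused at C4a/C8a) is a prenyl group on C4a, two hydrogens short, whose C2 is bonded to the oxygen on C8a. Cutting O1–C2 therefore leads back to an ortho-prenylphenol.
- Further cuts: the C8–CH2 bond of the second prenyl group (traced through a [3,3] shift to an O7–CMe2 ether bond), the aryl–CH2 bond of the first prenyl group (C4a–C4), and the C(=O)–CH2 bond of the three-carbon chain.
- Forward: rings A (resorcinol ring) and B (4-hydroxyphenyl ring) are bought. The chain is joined first (steps 3 and 4), the first prenyl group is coupled on (step 5), the pyran ring is closed by DDQ (step 7), and the C8 prenyl group follows by O-alkylation and Claisen shift (steps 9 and 10) before desilylation.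
- Stereochemistry: the target has no stereocentre, and C3=C4 is held cis by the ring. The carbinol centre made in step 3 is racemic and is oxidised away in step 4.

Key step: step 7

Remark on the chemistry: ring B is carried as its triisopropylsilyl ether, because an aryl triisopropylsilyl ether should outlast the acidic removal of the methoxymethyl groups in step 6 far better than a tert-butyldimethylsilyl ether would.

**Step 1**
Reactants: 1 5-bromo-2,4-dihydroxybenzaldehyde
Product: 2 5-bromo-2,4-bis(methoxymethoxy)benzaldehyde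
Conditions: NaH, MOMCl, DMF, 0 °C to rt
Reagents that add atoms: chloromethyl methyl ether (MOMCl), COCCl
Why: Williamson-type O-alkylation of the two sodium phenoxides, in which excess NaH also deprotonates the hydrogen-bonded 2-hydroxyl so that both phenols are capped before the organomagnesium addition.

**Step 2**
Reactants: 3 4-(2-bromoethyl)phenol
Product: 4 [4-(2-bromoethyl)phenoxy]triisopropylsilane
Conditions: TIPSCl, imidazole, CH2Cl2, 0 °C to rt
Reagents that add atoms: chlorotriisopropylsilane (TIPSCl), CC(C)[Si](Cl)(C(C)C)C(C)C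
Why: Imidazole-promoted silylation of a phenol, which leaves the primary bromide untouched at room temperature and gives an ether that tolerates Grignard formation and mild acid.

**Step 3**
Reactants: 4 [4-(2-bromoethyl)phenoxy]triisopropylsilane; 2 5-bromo-2,4-bis(methoxymethoxy)benzaldehyde
Product: 7 1-[5-bromo-2,4-bis(methoxymethoxy)phenyl]-3-[4-(triisopropylsilyloxy)phenyl]propan-1-ol (racemic), via Grignard reagent 5 (not isolated), via bromomagnesium alkoxide 6 (not isolated)
Conditions: Mg, THF, 40 °C; then 2, THF, −20 to 0 °C; H2O quench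
Reagents that add atoms: none
Why: Grignard addition of a primary alkylmagnesium bromide to an aryl aldehyde, which is much faster than any exchange at the aryl bromide at low temperature and forms the carbinol centre as a racemate that step 4 removes.

**Step 4**
Reactants: 7 1-[5-bromo-2,4-bis(methoxymethoxy)phenyl]-3-[4-(triisopropylsilyloxy)phenyl]propan-1-ol
Product: 8 1-[5-bromo-2,4-bis(methoxymethoxy)phenyl]-3-[4-(triisopropylsilyloxy)phenyl]propan-1-one
Conditions: Dess–Martin periodinane, CH2Cl2, 0 °C to rt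
Reagents that add atoms: none
Why: Dess–Martin oxidation of a secondary benzylic alcohol to the aryl ketone under near-neutral conditions that spare the acetals, the silyl ether and the aryl bromide.

**Step 5**
Reactants: 8 1-[5-bromo-2,4-bis(methoxymethoxy)phenyl]-3-[4-(triisopropylsilyloxy)phenyl]propan-1-one; 9 tributyl(3-methylbut-2-enyl)stannane
Product: 10 1-[2,4-bis(methoxymethoxy)-5-(3-methylbut-2-enyl)phenyl]-3-[4-(triisopropylsilyloxy)phenyl]propan-1-one
Conditions: Pd(PPh3)4 (5 mol%), DMF, 100 °C
Reagents that add atoms: none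
Why: Stille cross-coupling of an aryl bromide with an allylic stannane, in which Pd(PPh3)4 is expected to deliver the allyl unit through its primary carbon and which needs neither base nor fluoride, so ketone, acetals and silyl ether are not at risk.

**Step 6**
Reactants: 10 1-[2,4-bis(methoxymethoxy)-5-(3-methylbut-2-enyl)phenyl]-3-[4-(triisopropylsilyloxy)phenyl]propan-1-one
Product: 11 1-[2,4-dihydroxy-5-(3-methylbut-2-enyl)phenyl]-3-[4-(triisopropylsilyloxy)phenyl]propan-1-one
Conditions: HCl (1 M), MeOH, 40 °C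
Reagents that add atoms: none
Why: Acid-catalysed acetal exchange with methanol removes both methoxymethyl groups under conditions mild enough that the trisubstituted olefin should not add the neighbouring phenol and the triisopropylsilyl ether should stay on.

**Step 7**
Reactants: 11 1-[2,4-dihydroxy-5-(3-methylbut-2-enyl)phenyl]-3-[4-(triisopropylsilyloxy)phenyl]propan-1-one
Product: 13 1-(7-hydroxy-2,2-dimethyl-2H-chromen-6-yl)-3-[4-(triisopropylsilyloxy)phenyl]propan-1-one, via ortho-quinone methide 12 (not isolated)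
Conditions: DDQ (1.05 equiv), benzene, 80 °C
Reagents that add atoms: none
Why: DDQ takes a hydride from the ArCH2 of the prenyl group, which is both benzylic and allylic and is conjugated to the 4-hydroxyl (ortho) and the 2-hydroxyl (para), and loss of the 4-OH proton then gives the (Z)-ortho-quinone methide 12, a 1-oxatriene. This intermediate closes by thermal disrotatory oxa-6π electrocyclisation between the carbonyl oxygen and the dimethyl-substituted terminus, forming O1–C2 and the six-membered 2H-pyran while the benzene ring is regained. The closest known reaction type is the DDQ cyclodehydrogenation of ortho-(3-methylbut-2-enyl)phenols, acylresorcinols among them, to 2,2-dimethyl-2H-chromenes. No stereocentre arises, since C2 carries two methyl groups. Regioselectivity is fixed by the substrate: only the 4-hydroxyl sits next to the prenyl group, the 2-hydroxyl is para to it and bound to the ketone by a hydrogen bond, so the linear 6-acyl-7-hydroxychromene is the only pyran that can form. Chemoselectivity rests on the far weaker activation of the CH2 next to ring B (one silyloxy donor) and of the CH2 next to the ketone, which about one equivalent of DDQ should leave alone.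

**Step 8**
Reactants: 14 2-methylbut-3-en-2-ol
Product: 16 tert-butyl 2-methylbut-3-en-2-yl carbonate, via lithium alkoxide 15 (not isolated)
Conditions: n-BuLi, THF, −78 °C; then Boc2O, −78 °C to rt
Reagents that add atoms: di-tert-butyl dicarbonate (Boc2O), CC(C)(C)OC(=O)OC(=O)OC(C)(C)C
Why: Acylation of a lithium tertiary alkoxide with Boc2O gives the mixed carbonate, the ionisable allyl donor needed for palladium-catalysed allylation.

**Step 9**
Reactants: 13 1-(7-hydroxy-2,2-dimethyl-2H-chromen-6-yl)-3-[4-(triisopropylsilyloxy)phenyl]propan-1-one; 16 tert-butyl 2-methylbut-3-en-2-yl carbonate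
Product: 17 1-[2,2-dimethyl-7-(2-methylbut-3-en-2-yloxy)-2H-chromen-6-yl]-3-[4-(triisopropylsilyloxy)phenyl]propan-1-one
Conditions: Pd(PPh3)4 (5 mol%), THF, 0 °C to rt
Reagents that add atoms: none
Why: Tsuji–Trost O-allylation, in which zerovalent palladium ionises the carbonate with loss of CO2, the tert-butoxide set free deprotonates the 7-hydroxyl, and the phenoxide attacks the more substituted allyl terminus under kinetic control to give the tertiary ether.

**Step 10**
Reactants: 17 1-[2,2-dimethyl-7-(2-methylbut-3-en-2-yloxy)-2H-chromen-6-yl]-3-[4-(triisopropylsilyloxy)phenyl]propan-1-one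
Product: 19 1-[7-hydroxy-2,2-dimethyl-8-(3-methylbut-2-enyl)-2H-chromen-6-yl]-3-[4-(triisopropylsilyloxy)phenyl]propan-1-one, via cyclohexadienone 18 (not isolated)
Conditions: toluene, 110 °C, sealed tube
Reagents that add atoms: none
Why: Aromatic Claisen rearrangement, a [3,3] shift that can only end at C8 because C6 carries the acyl group, turns the 1,1-dimethylallyl ether into the 3-methylbut-2-enyl side chain by allyl inversion, and tautomerisation of dienone 18 (transient C8 centre) restores the hydrogen-bonded phenol.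

**Step 11**
Reactants: 19 1-[7-hydroxy-2,2-dimethyl-8-(3-methylbut-2-enyl)-2H-chromen-6-yl]-3-[4-(triisopropylsilyloxy)phenyl]propan-1-one
Product: 20 1-[7-hydroxy-2,2-dimethyl-8-(3-methylbut-2-enyl)-2H-chromen-6-yl]-3-(4-hydroxyphenyl)propan-1-one
Conditions: Bu4NF, AcOH, THF, 0 °C
Reagents that add atoms: none
Why: Fluoride-induced cleavage of an aryl silyl ether, driven by the strength of the Si–F bond and buffered with acetic acid so that chromene, prenyl group and ketone are not exposed to free phenoxide.

**Compound list**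

1 | 5-bromo-2,4-dihydroxybenzaldehyde | O=Cc1cc(Br)c(O)cc1O | starting material
2 | 5-bromo-2,4-bis(methoxymethoxy)benzaldehyde | COCOc1cc(OCOC)c(Br)cc1C=O | intermediate
3 | 4-(2-bromoethyl)phenol | Oc1ccc(CCBr)cc1 | starting material
4 | [4-(2-bromoethyl)phenoxy]triisopropylsilane | CC(C)[Si](Oc1ccc(CCBr)cc1)(C(C)C)C(C)C | intermediate
5 | {2-[4-(triisopropylsilyloxy)phenyl]ethyl}magnesium bromide | CC(C)[Si](Oc1ccc(CC[Mg]Br)cc1)(C(C)C)C(C)C | intermediate
6 | bromomagnesium 1-[5-bromo-2,4-bis(methoxymethoxy)phenyl]-3-[4-(triisopropylsilyloxy)phenyl]propan-1-olate (racemic) | COCOc1cc(OCOC)c(Br)cc1C(O[Mg]Br)CCc1ccc(O[Si](C(C)C)(C(C)C)C(C)C)cc1 | intermediate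
7 | 1-[5-bromo-2,4-bis(methoxymethoxy)phenyl]-3-[4-(triisopropylsilyloxy)phenyl]propan-1-ol (racemic) | COCOc1cc(OCOC)c(Br)cc1C(O)CCc1ccc(O[Si](C(C)C)(C(C)C)C(C)C)cc1 | intermediate
8 | 1-[5-bromo-2,4-bis(methoxymethoxy)phenyl]-3-[4-(triisopropylsilyloxy)phenyl]propan-1-one | COCOc1cc(OCOC)c(Br)cc1C(=O)CCc1ccc(O[Si](C(C)C)(C(C)C)C(C)C)cc1 | intermediate
9 | tributyl(3-methylbut-2-enyl)stannane | CC(C)=CC[Sn](CCCC)(CCCC)CCCC | starting material
10 | 1-[2,4-bis(methoxymethoxy)-5-(3-methylbut-2-enyl)phenyl]-3-[4-(triisopropylsilyloxy)phenyl]propan-1-one | COCOc1cc(OCOC)c(CC=C(C)C)cc1C(=O)CCc1ccc(O[Si](C(C)C)(C(C)C)C(C)C)cc1 | intermediate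
11 | 1-[2,4-dihydroxy-5-(3-methylbut-2-enyl)phenyl]-3-[4-(triisopropylsilyloxy)phenyl]propan-1-one | CC(C)=CCc1cc(C(=O)CCc2ccc(O[Si](C(C)C)(C(C)C)C(C)C)cc2)c(O)cc1O | intermediate
12 | (6Z)-3-hydroxy-6-(3-methylbut-2-enylidene)-4-{3-[4-(triisopropylsilyloxy)phenyl]propanoyl}cyclohexa-2,4-dien-1-one | CC(C)=C/C=C1\C(=O)C=C(O)C(C(=O)CCc2ccc(O[Si](C(C)C)(C(C)C)C(C)C)cc2)=C1 | intermediate
13 | 1-(7-hydroxy-2,2-dimethyl-2H-chromen-6-yl)-3-[4-(triisopropylsilyloxy)phenyl]propan-1-one | CC1(C)C=Cc2cc(C(=O)CCc3ccc(O[Si](C(C)C)(C(C)C)C(C)C)cc3)c(O)cc2O1 | intermediate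
14 | 2-methylbut-3-en-2-ol | C=CC(C)(C)O | starting material
15 | lithium 2-methylbut-3-en-2-olate | C=CC(C)(C)[O-].[Li+] | intermediate
16 | tert-butyl 2-methylbut-3-en-2-yl carbonate | C=CC(C)(C)OC(=O)OC(C)(C)C | intermediate
17 | 1-[2,2-dimethyl-7-(2-methylbut-3-en-2-yloxy)-2H-chromen-6-yl]-3-[4-(triisopropylsilyloxy)phenyl]propan-1-one | C=CC(C)(C)Oc1cc2OC(C)(C)C=Cc2cc1C(=O)CCc1ccc(O[Si](C(C)C)(C(C)C)C(C)C)cc1 | intermediate
18 | 2,2-dimethyl-8-(3-methylbut-2-enyl)-6-{3-[4-(triisopropylsilyloxy)phenyl]propanoyl}-2H-chromen-7(8H)-one (racemic) | CC(C)=CCC1C(=O)C(C(=O)CCc2ccc(O[Si](C(C)C)(C(C)C)C(C)C)cc2)=CC2=C1OC(C)(C)C=C2 | intermediate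
19 | 1-[7-hydroxy-2,2-dimethyl-8-(3-methylbut-2-enyl)-2H-chromen-6-yl]-3-[4-(triisopropylsilyloxy)phenyl]propan-1-one | CC(C)=CCc1c(O)c(C(=O)CCc2ccc(O[Si](C(C)C)(C(C)C)C(C)C)cc2)cc2c1OC(C)(C)C=C2 | intermediate
20 | 1-[7-hydroxy-2,2-dimethyl-8-(3-methylbut-2-enyl)-2H-chromen-6-yl]-3-(4-hydroxyphenyl)propan-1-one | CC(C)=CCc1c(O)c(C(=O)CCc2ccc(O)cc2)cc2c1OC(C)(C)C=C2 | target

**Step count**

Total steps: 11. Longest linear sequence: 9 steps (steps 1, 3, 4, 5, 6, 7, 9, 10 and 11 from compound 1).

**Steps most likely to fail**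

Step 9. The 7-hydroxyl is hydrogen-bonded to the ketone and may be alkylated slowly. Palladium may also re-ionise the tertiary ether and equilibrate it to the linear prenyl ether, which would place the wrong allyl isomer on C8 in step 10. Fallback: setting out from 13, copper-catalysed O-alkylation with 3-chloro-3-methylbut-1-yne (DBU, CuCl2 catalytic, MeCN, 0 °C) should give 1-[2,2-dimethyl-7-(2-methylbut-3-yn-2-yloxy)-2H-chromen-6-yl]-3-[4-(triisopropylsilyloxy)phenyl]propan-1-one F1. Semi-hydrogenation of the alkyne (H2, Pd/CaCO3 poisoned with Pb(OAc)2, quinoline, EtOAc, rt) then comes back to the route at 17.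

Step 7. The acyl group slows hydride abstraction, and forcing the reaction may dehydrogenate the CH2–CH2 tether towards the enone or oxidise the chromene further. Fallback: setting out from 11, PhSeCl (CH2Cl2, −78 °C) should close the same O1–C2 bond by 6-endo selenoetherification, the phenol oxygen attacking the tertiary end of the seleniranium ion. This gives racemic 1-[7-hydroxy-2,2-dimethyl-3-(phenylselanyl)-3,4-dihydro-2H-chromen-6-yl]-3-[4-(triisopropylsilyloxy)phenyl]propan-1-one F2. Oxidation with H2O2 (THF, 0 °C to rt) leads to the selenoxide 1-[7-hydroxy-2,2-dimethyl-3-(phenylseleninyl)-3,4-dihydro-2H-chromen-6-yl]-3-[4-(triisopropylsilyloxy)phenyl]propan-1-one F3. Its syn-elimination can only take a hydrogen from C4, so it comes back to the route at 13.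

Step 5. Oxidative addition into the electron-rich, ortho-alkoxylated aryl bromide may be slow, and the allyl group may be transferred through its tertiary end to give the 1,1-dimethylallyl isomer. Fallback: setting out from 8, Stille coupling with allyltributylstannane (Pd(PPh3)4, DMF, 100 °C), which has no such ambiguity, should give 1-[2,4-bis(methoxymethoxy)-5-(prop-2-enyl)phenyl]-3-[4-(triisopropylsilyloxy)phenyl]propan-1-one F4. Cross-metathesis with 2-methylbut-2-ene (second-generation Grubbs catalyst, CH2Cl2, 40 °C) then comes back to the route at 10.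

**Further compounds**

F1 | step 9 | 1-[2,2-dimethyl-7-(2-methylbut-3-yn-2-yloxy)-2H-chromen-6-yl]-3-[4-(triisopropylsilyloxy)phenyl]propan-1-one | C#CC(C)(C)Oc1cc2OC(C)(C)C=Cc2cc1C(=O)CCc1ccc(O[Si](C(C)C)(C(C)C)C(C)C)cc1
F2 | step 7 | 1-[7-hydroxy-2,2-dimethyl-3-(phenylselanyl)-3,4-dihydro-2H-chromen-6-yl]-3-[4-(triisopropylsilyloxy)phenyl]propan-1-one (racemic) | CC1(C)Oc2cc(O)c(C(=O)CCc3ccc(O[Si](C(C)C)(C(C)C)C(C)C)cc3)cc2CC1[Se]c1ccccc1
F3 | step 7 | 1-[7-hydroxy-2,2-dimethyl-3-(phenylseleninyl)-3,4-dihydro-2H-chromen-6-yl]-3-[4-(triisopropylsilyloxy)phenyl]propan-1-one | CC1(C)Oc2cc(O)c(C(=O)CCc3ccc(O[Si](C(C)C)(C(C)C)C(C)C)cc3)cc2CC1[Se](=O)c1ccccc1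
F4 | step 5 | 1-[2,4-bis(methoxymethoxy)-5-(prop-2-enyl)phenyl]-3-[4-(triisopropylsilyloxy)phenyl]propan-1-one | C=CCc1cc(C(=O)CCc2ccc(O[Si](C(C)C)(C(C)C)C(C)C)cc2)c(OCOC)cc1OCOC
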